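**Retrosynthetic overview**
1. Target 16 ⇐ benzyl-protected 4-alkylguaiacol diol 14: the last step oxygenates ring A (the methoxy-dihydroxyphenyl ring) ortho to its OH (Teuber oxidation, then H2, which also removes the benzyl group of ring B).
2. syn-1,3-Diol 14 ⇐ (5S)-β-hydroxy ketone 12 (Narasaka–Prasad reduction; C3 is set from C5).
3. Key disconnection, ring A aryl–C1 bond: radical ring-opening arylation of cyclopropanol 8 with 4-bromo-2-methoxyphenol 11 (strain-release β-keto alkyl radical captured by aryl–nickel), which also unmasks the C3 ketone.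
4. 8 ⇐ (S)-β-lactone 7 (Kulinkovich; C1–C2 come from EtMgBr) ⇐ aldehyde 4 + ketene (catalytic asymmetric [2+2], sets C5) ⇐ 4-iodophenol + allyl alcohol (Heck); 11 ⇐ catechol.
5. Ring order: no ring of the target is built (both arenes enter as C6 units); the auxiliary oxetanone (step 3) and then the cyclopropane (step 4) are formed and opened again in steps 4 and 7.

Assumption 1: in step 3 the L-valinol-derived (S,S)-ligand gives the (4S)-lactone, as it does with 3-phenylpropanal; should the sign be opposite, the mirror-image ligand is used and nothing else changes.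
Assumption 2: a telescoped operation whose intermediate is not isolated is counted as one step; the ee of 7 (about 90% expected) is raised by recrystallisation of 8 or 14 if needed.

**Route**

Step 1
Reactants: 1 4-iodophenol
Product: 2 1-(benzyloxy)-4-iodobenzene
Conditions: BnBr (1.1 equiv), K2CO3 (1.5 equiv), acetone, reflux
Reagents that add atoms: benzyl bromide, BrCc1ccccc1
Why: Williamson ether synthesis; the benzyl ether keeps the ring B phenol out of the phenol oxidation of step 9 and is removed in that same step.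

Step 2
Reactants: 2 1-(benzyloxy)-4-iodobenzene; 3 prop-2-en-1-ol (allyl alcohol)
Product: 4 3-[4-(benzyloxy)phenyl]propanal
Conditions: Pd(OAc)2 (2 mol%), Bu4NCl (1 equiv), NaHCO3 (2.5 equiv), DMF, 40 °C
Reagents that add atoms: none
Why: Heck arylation of allyl alcohol under Jeffery conditions, in which the aryl–palladium species adds to the terminal alkene carbon and β-hydride elimination towards the carbinol gives an enol that tautomerises to the saturated aldehyde; no stereocentre is formed.

Step 3
Reactants: 4 3-[4-(benzyloxy)phenyl]propanal; 5 acetyl bromide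
Product: 7 (4S)-4-{2-[4-(benzyloxy)phenyl]ethyl}oxetan-2-one, via ketene 6 (not isolated)
Conditions: AlMe3 (10 mol%), (S,S)-N-benzyl-N,N-bis[3-methyl-2-(trifluoromethanesulfonamido)butyl]amine (10 mol%), iPr2NEt (1.7 equiv), AcBr (1.9 equiv), CH2Cl2, −50 °C
Reagents that add atoms: none
Why: Catalytic asymmetric acyl halide–aldehyde cyclocondensation, a formal [2+2] cycloaddition of ketene (made in the flask from 5 and the amine) with the aldehyde bound to the chiral trivalent aluminium Lewis acid, which sets C5 of the target as S by catalyst control.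

Step 4
Reactants: 7 (4S)-4-{2-[4-(benzyloxy)phenyl]ethyl}oxetan-2-one
Product: 8 1-[(2S)-4-[4-(benzyloxy)phenyl]-2-hydroxybutyl]cyclopropan-1-ol
Conditions: EtMgBr (3.0 equiv, added over 2 h), Ti(OiPr)4 (0.3 equiv), THF, 0 °C to rt; aq. NH4Cl
Reagents that add atoms: ethylmagnesium bromide, CC[Mg]Br
Why: Proposed new method: Kulinkovich cyclopropanation applied to a β-lactone, in which the titanacyclopropane made from EtMgBr and Ti(OiPr)4 acts as a 1,2-dicarbanion that adds to the acyl carbon, strain-assisted acyl–oxygen cleavage frees the C5 alkoxide and the β-titanio ketone closes to the cyclopropoxide, the closest known reactions being the Kulinkovich reaction of γ- and δ-lactones and of β-hydroxy esters (an isopropyl ester formed by prior alcoholysis of the lactone would give the same product), and the C5 stereocentre is not touched.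

Step 5
Reactants: 9 benzene-1,2-diol (catechol)
Product: 10 2-methoxyphenol (guaiacol)
Conditions: MeI (1.0 equiv), K2CO3 (1.0 equiv), acetone, reflux
Reagents that add atoms: iodomethane, CI
Why: Williamson mono-O-methylation with one equivalent of MeI, a statistical reaction from which guaiacol is separated from unreacted catechol and 1,2-dimethoxybenzene by extraction and distillation.

Step 6
Reactants: 10 2-methoxyphenol
Product: 11 4-bromo-2-methoxyphenol
Conditions: NBS (1.0 equiv), MeCN, 0 °C to rt
Reagents that add atoms: N-bromosuccinimide, O=C1CCC(=O)N1Br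
Why: Electrophilic aromatic bromination, in which the free OH is the stronger director and its open para position is substituted.

Step 7 (key step)
Reactants: 8 1-[(2S)-4-[4-(benzyloxy)phenyl]-2-hydroxybutyl]cyclopropan-1-ol; 11 4-bromo-2-methoxyphenol (1.5 equiv)
Product: 12 (5S)-7-[4-(benzyloxy)phenyl]-5-hydroxy-1-(4-hydroxy-3-methoxyphenyl)heptan-3-one
Conditions: NiBr2·dme (10 mol%; dme = 1,2-dimethoxyethane), 4,4'-di-tert-butyl-2,2'-bipyridine (12 mol%), 4CzIPN (2,4,5,6-tetra(carbazol-9-yl)isophthalonitrile, 2 mol%), Ti(OiPr)4 (30 mol%), 2,6-lutidine (2 equiv), DMA, blue LEDs (450 nm), rt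
Reagents that add atoms: none
Why: Dual photoredox/nickel ring-opening arylation of a cyclopropanol (a radical homoenolate cross-coupling), in which single-electron oxidation of the titanium cyclopropoxide by excited 4CzIPN triggers strain-driven β-scission to the primary β-keto alkyl radical, this radical is captured by the aryl–nickel bromide formed from 11 and zerovalent nickel, and reductive elimination from trivalent nickel forms the aryl–C1 bond while unveiling the C3 ketone, with free OH groups tolerated and C5 untouched.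

Step 8
Reactants: 12 (5S)-7-[4-(benzyloxy)phenyl]-5-hydroxy-1-(4-hydroxy-3-methoxyphenyl)heptan-3-one
Product: 14 (3R,5S)-7-[4-(benzyloxy)phenyl]-1-(4-hydroxy-3-methoxyphenyl)heptane-3,5-diol, via boron chelate 13 (not isolated)
Conditions: Et2BOMe (2.2 equiv), THF/MeOH 4:1, −78 °C; NaBH4 (1.5 equiv), −78 °C; MeOH co-evaporation
Reagents that add atoms: none
Why: Narasaka–Prasad reduction, in which the diethylboron chelate holds the β-alkoxy ketone in a half-chair and external hydride attacks axially to give the 1,3-syn diol, so that C3 becomes R from C5 = S.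

Step 9
Reactants: 14 (3R,5S)-7-[4-(benzyloxy)phenyl]-1-(4-hydroxy-3-methoxyphenyl)heptane-3,5-diol
Product: 16 (3R,5S)-1-(3,4-dihydroxy-5-methoxyphenyl)-7-(4-hydroxyphenyl)heptane-3,5-diol, via ortho-quinone 15 (not isolated)
Conditions: (KSO3)2NO (2.5 equiv), KH2PO4, H2O/acetone, 0 °C; extraction into EtOAc; then H2 (1 atm), Pd/C (10 wt%), EtOAc/MeOH, rt
Reagents that add atoms: potassium nitrosodisulfonate, [K+].[K+].[O]N(S(=O)(=O)[O-])S(=O)(=O)[O-]
Why: Teuber oxidation of the para-blocked guaiacol at its free ortho position by the nitroxyl radical of Fremy's salt gives the 3-methoxy-ortho-quinone, and catalytic hydrogenation then reduces the quinone to the catechol and cleaves the benzyl ether in the same operation, leaving both stereocentres untouched.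

**Compound list**
1 | 4-iodophenol | Oc1ccc(I)cc1 | starting material
2 | 1-(benzyloxy)-4-iodobenzene | Ic1ccc(OCc2ccccc2)cc1 | intermediate
3 | prop-2-en-1-ol (allyl alcohol) | OCC=C | starting material
4 | 3-[4-(benzyloxy)phenyl]propanal | O=CCCc1ccc(OCc2ccccc2)cc1 | intermediate
5 | acetyl bromide | CC(=O)Br | starting material
6 | ketene (not isolated) | C=C=O | intermediate
7 | (4S)-4-{2-[4-(benzyloxy)phenyl]ethyl}oxetan-2-one | O=C1C[C@H](CCc2ccc(OCc3ccccc3)cc2)O1 | intermediate
8 | 1-[(2S)-4-[4-(benzyloxy)phenyl]-2-hydroxybutyl]cyclopropan-1-ol | OC1(C[C@@H](O)CCc2ccc(OCc3ccccc3)cc2)CC1 | intermediate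
9 | benzene-1,2-diol (catechol) | Oc1ccccc1O | starting material
10 | 2-methoxyphenol (guaiacol) | COc1ccccc1O | intermediate
11 | 4-bromo-2-methoxyphenol | COc1cc(Br)ccc1O | intermediate
12 | (5S)-7-[4-(benzyloxy)phenyl]-5-hydroxy-1-(4-hydroxy-3-methoxyphenyl)heptan-3-one | COc1cc(CCC(=O)C[C@@H](O)CCc2ccc(OCc3ccccc3)cc2)ccc1O | intermediate
13 | (5S)-7-[4-(benzyloxy)phenyl]-1-(4-hydroxy-3-methoxyphenyl)-3-oxoheptan-5-yl diethylborinate, boron chelated by the ketone oxygen (not isolated) | COc1cc(CCC(=O)C[C@@H](OB(CC)CC)CCc2ccc(OCc3ccccc3)cc2)ccc1O | intermediate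
14 | (3R,5S)-7-[4-(benzyloxy)phenyl]-1-(4-hydroxy-3-methoxyphenyl)heptane-3,5-diol | COc1cc(CC[C@@H](O)C[C@@H](O)CCc2ccc(OCc3ccccc3)cc2)ccc1O | intermediate
15 | 5-[(3R,5S)-7-[4-(benzyloxy)phenyl]-3,5-dihydroxyheptyl]-3-methoxycyclohexa-3,5-diene-1,2-dione (not isolated) | COC1=CC(CC[C@@H](O)C[C@@H](O)CCc2ccc(OCc3ccccc3)cc2)=CC(=O)C1=O | intermediate
16 | (3R,5S)-1-(3,4-dihydroxy-5-methoxyphenyl)-7-(4-hydroxyphenyl)heptane-3,5-diol | COc1cc(CC[C@@H](O)C[C@@H](O)CCc2ccc(O)cc2)cc(O)c1O | target

**Step count and risks**

Total step count: 9. Longest linear sequence: 7 (steps 1, 2, 3, 4, 7, 8, 9).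

Steps most likely to fail:

Step 7. The electron-rich free phenol of 11 can quench or be oxidised by the excited photocatalyst, the 1,3-diol motif can tie up titanium, and the β-keto alkyl radical can be reduced to the ethyl ketone. The fallback leaves the photochemical radical manifold and sets out from 8. Electrophilic ring opening with NBS (CH2Cl2, 0 °C) gives the β-bromo ketone (5S)-7-[4-(benzyloxy)phenyl]-1-bromo-5-hydroxyheptan-3-one F1, and Et3N eliminates HBr to the vinyl ketone (5S)-7-[4-(benzyloxy)phenyl]-5-hydroxyhept-1-en-3-one F2. A polar palladium-catalysed reductive Heck (conjugate) arylation of F2 with 11 (Pd(OAc)2, PPh3, HCO2Na, DMF, 80 °C) comes back to the route at 12.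

Step 4. EtMgBr may attack the strained lactone directly (ethyl ketone, tertiary alcohol) before it is transferred to titanium. The fallback sets out from 7: methanolysis (NaOMe cat., MeOH, 0 °C) opens the lactone to the acyclic ester methyl (3S)-5-[4-(benzyloxy)phenyl]-3-hydroxypentanoate F3. This is a well-behaved Kulinkovich substrate (EtMgBr 4 equiv, Ti(OiPr)4, THF) and returns to the route at 8.

Step 9. The ortho-quinone 15 can tautomerise to a quinone methide that the C5 hydroxyl traps as a tetrahydropyran, and over-oxidation is possible. The fallback replaces the oxidation by a formylation–Dakin sequence and sets out from 14. Magnesium-mediated ortho-formylation (MgCl2, Et3N, paraformaldehyde, MeCN, reflux) gives 5-[(3R,5S)-7-[4-(benzyloxy)phenyl]-3,5-dihydroxyheptyl]-2-hydroxy-3-methoxybenzaldehyde F4. Dakin oxidation (H2O2, NaOH aq., 0 °C, under N2) gives 5-[(3R,5S)-7-[4-(benzyloxy)phenyl]-3,5-dihydroxyheptyl]-3-methoxybenzene-1,2-diol F5, and hydrogenolysis (H2, Pd/C, EtOAc/MeOH) comes back to the route at 16.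

**Further compounds**
F1 | step 7 | (5S)-7-[4-(benzyloxy)phenyl]-1-bromo-5-hydroxyheptan-3-one | BrCCC(=O)C[C@@H](O)CCc1ccc(OCc2ccccc2)cc1
F2 | step 7 | (5S)-7-[4-(benzyloxy)phenyl]-5-hydroxyhept-1-en-3-one | C=CC(=O)C[C@@H](O)CCc1ccc(OCc2ccccc2)cc1
F3 | step 4 | methyl (3S)-5-[4-(benzyloxy)phenyl]-3-hydroxypentanoate | COC(=O)C[C@@H](O)CCc1ccc(OCc2ccccc2)cc1
F4 | step 9 | 5-[(3R,5S)-7-[4-(benzyloxy)phenyl]-3,5-dihydroxyheptyl]-2-hydroxy-3-methoxybenzaldehyde | COc1cc(CC[C@@H](O)C[C@@H](O)CCc2ccc(OCc3ccccc3)cc2)cc(C=O)c1O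
F5 | step 9 | 5-[(3R,5S)-7-[4-(benzyloxy)phenyl]-3,5-dihydroxyheptyl]-3-methoxybenzene-1,2-diol | COc1cc(CC[C@@H](O)C[C@@H](O)CCc2ccc(OCc3ccccc3)cc2)cc(O)c1O
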